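**Plan**

- Retrosynthetic cuts, in order: the C8–O angelate ester; the furanone O–C3 bond (transannular hydration/cyclodehydration of a 4‑hydroxy‑2‑ynone); C1–C10 (acetylide plus methyl ketone, the ring-closing cut); C3–C4 (alkenyl iodide plus ynal); C4=C5 (iodo-Wittig); C8–C9 (acetone aldol); C7–C8 and C11–CH3 (conjugate addition/methylation of a butenolide).
- Enabling feature: the 3(2H)-furanone ring (O, C3, C2, C1, C10) is the cyclodehydrated form of the 4‑hydroxy‑2‑yn‑1‑one C10(OH)–C1≡C2–C3(=O). C10 is therefore a tertiary propargylic carbinol, made from a C10 methyl ketone and a C1 acetylide. The C1≡C2 rod, the Z C4=C5 olefin and the trans-fused lactone (C6, C7, C11, C12, O) pre-bend the seco chain for closure of the ten-membered carbocycle C1–C10.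
- Forward order of rings: lactone ring bought as a butenolide; ten-membered carbocycle by C1–C10 closure (step 10); furanone ring by transannular O–C3 closure (step 12); angelate last.
- Stereochemistry: C6 is bought; C7 and C11 are relayed from C6 in one three-component operation; C8 is set by L‑proline catalyst control; C10 is set in the ring closure by 1,3‑induction from C8; the Z C4=C5 geometry comes from the iodo-ylide olefination and a retentive coupling; the angelate geometry is bought.

Key step: step 10

Remark: germacrane numbering of the target is used for all intermediates (C1 ketone, C3 enol-ether carbon, C4=C5, C6 lactone oxygen, C8 ester oxygen, C10 quaternary, C11 methyl-bearing, C12 lactone carbonyl); the C3 carbinol in 19, 20, 21 and 22 is carried as both epimers (drawn without configuration), which converge at ketone 23.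

**Route**

Step 1
Reactants: 1 (S)-5-(hydroxymethyl)furan-2(5H)-one
Product: 2 (S)-5-[(triethylsilyloxy)methyl]furan-2(5H)-one
Conditions: TESCl, imidazole, CH2Cl2, 0 °C
Reagents that add atoms: chlorotriethylsilane (TESCl), CC[Si](Cl)(CC)CC
Why: Standard silylation of a primary alcohol that leaves the bought C6 stereocenter untouched, the primary triethylsilyl ether being chosen because it can later be oxidised directly to the aldehyde.

Step 2
Reactants: 2 (S)-5-[(triethylsilyloxy)methyl]furan-2(5H)-one; 3 vinylmagnesium bromide; 4 iodomethane
Product: 6 (3S,4S,5S)-3-methyl-5-[(triethylsilyloxy)methyl]-4-vinyldihydrofuran-2(3H)-one (all-trans lactone), via magnesium enolate 5 (not isolated)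
Conditions: 3 (1.3 equiv), CuBr·SMe2 (10 mol%), THF, −78 °C; then 4, DMPU, −78 to −20 °C
Reagents that add atoms: none
Why: Copper-catalysed conjugate addition followed by enolate alkylation (three-component vicinal difunctionalisation), in which the vinyl group adds to C7 anti to the C6 CH2OTES group and iodomethane then alkylates the C11 enolate anti to the new C7 vinyl group, so that C7 and C11 are both relayed from C6.

Step 3
Reactants: 6 all-trans lactone TES ether
Product: 7 (2S,3S,4S)-4-methyl-5-oxo-3-vinyltetrahydrofuran-2-carbaldehyde (C5 aldehyde)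
Conditions: (COCl)2, DMSO, CH2Cl2, −78 to −40 °C; Et3N, −78 to 0 °C
Reagents that add atoms: none
Why: Swern oxidation applied directly to a primary triethylsilyl ether, in which the chlorosulfonium salt cleaves the O–Si bond and the alkoxysulfonium ion collapses to the aldehyde without forming a stereocenter, the crude aldehyde being used at once to avoid epimerisation at C6.

Step 4
Reactants: 7 C5 aldehyde; 8 ethyltriphenylphosphonium iodide
Product: 12 (3S,4S,5S)-5-[(Z)-2-iodoprop-1-en-1-yl]-3-methyl-4-vinyldihydrofuran-2(3H)-one, via ethylidene ylide 9 (not isolated), via iodophosphonium salt 10 (not isolated), via iodo ylide 11 (not isolated)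
Conditions: 8, n-BuLi, THF, 0 °C; I2, −78 °C; NaN(SiMe3)2, −20 °C; then 7, −78 °C
Reagents that add atoms: iodine, [I][I]
Why: Stork–Zhao iodo-olefination (Wittig reaction of an α-iodo ylide), which under kinetic cis-oxaphosphetane control should place iodine cis to the C6 substituent and thereby fix the later Z geometry of C4=C5.

Step 5
Reactants: 12 (Z)-alkenyl iodide with C7 vinyl group
Product: 14 (2S,3S,4S)-2-[(Z)-2-iodoprop-1-en-1-yl]-4-methyl-5-oxotetrahydrofuran-3-carbaldehyde (C8 aldehyde), via diol 13 (not isolated)
Conditions: OsO4 (2 mol%), NaIO4, 2,6-lutidine, dioxane/H2O, rt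
Reagents that add atoms: osmium tetroxide, O=[Os](=O)(=O)=O (catalytic; its oxygen is replenished from sodium periodate, [Na+].[O-]I(=O)(=O)=O)
Why: Lemieux–Johnson dihydroxylation and glycol cleavage, expected to be chemoselective for the monosubstituted vinyl group because the trisubstituted iodoalkene is deactivated by iodine and more hindered, while C7 stays in its thermodynamically preferred trans,trans arrangement.

Step 6
Reactants: 14 C8 aldehyde; 15 acetone
Product: 16 β-hydroxy ketone (8R carbinol carrying the C9–C10(=O)–CH3 chain; C6, C7, C11 as in the target)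
Conditions: L-proline (30 mol%), 15/DMSO 1:4, rt
Reagents that add atoms: none
Why: Proline-catalysed direct aldol reaction (enamine catalysis) in which the acetone enamine attacks the Re face of the α-branched aldehyde through the carboxylic-acid-organised chair transition state, which should set C8 as R under catalyst control.

Step 7
Reactants: 16 β-hydroxy ketone
Product: 17 C8 tert-butyldimethylsilyl ether of 16
Conditions: TBSOTf, 2,6-lutidine, CH2Cl2, −78 °C
Reagents that add atoms: tert-butyldimethylsilyl triflate (TBSOTf), CC(C)(C)[Si](C)(C)OS(=O)(=O)C(F)(F)F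
Why: Silylation of a secondary alcohol with a silyl triflate at low temperature, which should outpace enol silylation of the methyl ketone and gives an ether that blocks translactonisation to O8 and is a poor leaving group in the later basic step.

Step 8
Reactants: 17 alkenyl iodide ketone; 18 3-(trimethylsilyl)propynal
Product: 19 C3 carbinol (both epimers) with the trimethylsilyl-capped C1≡C2 alkyne and Z C4=C5 olefin
Conditions: CrCl2 (6 equiv), NiCl2 (2 mol%), DMSO, rt
Reagents that add atoms: none
Why: Nozaki–Hiyama–Kishi coupling, in which the alkenylchromium species formed with retention of olefin geometry adds only to the aldehyde and spares ketone, lactone and silyl ether, the uncontrolled C3 carbinol being harmless because it is oxidised in step 11.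

Step 9
Reactants: 19 silyl-capped alkyne
Product: 20 terminal alkyne (seco compound with free C3 hydroxyl and C10 methyl ketone)
Conditions: K2CO3 (0.3 equiv), MeOH, 0 °C
Reagents that add atoms: none
Why: Base-catalysed methanolysis of the alkynyl C–Si bond, mild enough to spare the lactone, the β-silyloxy ketone and the TBS ether.

Step 10
Reactants: 20 seco alkyne ketone
Product: 22 ten-membered enyne diol (10R tertiary propargylic alcohol; C3 carbinol as both epimers; C8 OTBS; trans-lactone), via dianion 21 (not isolated)
Conditions: CeCl3 (4 equiv), KN(SiMe3)2 (2.1 equiv), THF (0.002 M), −78 to −40 °C; aq NH4Cl, −40 °C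
Reagents that add atoms: none
Why: KN(SiMe3)2 removes the C3 hydroxyl proton and the terminal alkyne proton, and transmetalation to cerium gives a weakly basic but strongly nucleophilic acetylide that adds 1,2 to the cerium-activated C10 methyl ketone, forming the C1–C10 bond. The closest known reaction type is the intramolecular acetylide-to-carbonyl addition (Favorskii-type alkynylation) used to close nine- and ten-membered cycloalkyne rings onto ketones with the same amide/CeCl3 combination. The ten-membered carbocycle C1–C10 closes in the 10-exo-trig mode and no other ring forms; the colinear C10–C1≡C2–C3 unit, the Z C4=C5 olefin and the trans-fused lactone at C6–C7 leave few rotatable bonds and bring C1 within reach of C10. The new stereocenter C10 is controlled by 1,3-induction from C8: in the non-chelated, dipole-opposed arrangement of the C8–OTBS and C10=O bonds the tethered acetylide should reach the carbonyl face that places the new C10–O anti to C8–O along the ring (10R, methyl on the face of the C8 oxygen). The step needs addition to outrun enolisation of the methyl ketone, β-elimination of the C8 silyloxy group, attack on the lactone and oligomerisation; these are addressed by the low basicity of the organocerium species, the poor leaving-group ability of the silyl ether at −78 °C, the higher electrophilicity of the ketone, high dilution, and a cold quench that prevents O8-to-O10 silyl migration.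

Step 11
Reactants: 22 ten-membered enyne diol
Product: 23 macrocyclic 4-hydroxy-2-ynone (C3 ketone)
Conditions: MnO2 (excess), CH2Cl2, rt
Reagents that add atoms: none
Why: Manganese dioxide oxidation, selective for the doubly activated (allylic and propargylic) C3 alcohol, while the tertiary C10 alcohol cannot be oxidised and the two C3 epimers converge.

Step 12
Reactants: 23 macrocyclic ynone
Product: 25 furanone TBS ether (3(2H)-furanone ring closed), via diketone 24 (not isolated)
Conditions: (4-CF3C6H4)3PAuCl (5 mol%), AgOTf (5 mol%), toluene (not dried), rt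
Reagents that add atoms: water, O (adventitious and catalytic: one molecule adds at C1 and one is released from C3)
Why: Gold-catalysed isomerisation of a 4-hydroxy-2-yn-1-one to a 3(2H)-furanone, in which cationic monovalent gold activates C1≡C2 for addition of water at C1 (β to the C3 ketone) and the resulting 1,3-diketone is trapped transannularly by the C10 hydroxyl at C3 with loss of water, the C10 configuration being retained.

Step 13
Reactants: 25 furanone TBS ether
Product: 26 C8 alcohol
Conditions: HF·pyridine, pyridine, THF, 0 °C to rt
Reagents that add atoms: none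
Why: Fluoride-mediated desilylation under buffered acidic conditions, which avoids the alkoxide that could translactonise from O6 to O8 or open the furanone.

Step 14
Reactants: 26 C8 alcohol; 27 angelic acid
Product: 29 target 8-O-angelate, via mixed anhydride 28 (not isolated)
Conditions: 27, 2,4,6-trichlorobenzoyl chloride, Et3N, toluene, rt; then 26, toluene, 80 °C
Reagents that add atoms: none
Why: Yamaguchi-type esterification through the mixed anhydride without a nucleophilic amine catalyst, conditions under which the (Z)-2-methylbut-2-enoyl group should be transferred without isomerisation to the tiglate and no stereocenter is touched.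

**Compound list**

1 | (S)-5-(hydroxymethyl)furan-2(5H)-one | OC[C@H]1OC(=O)C=C1 | starting material
2 | (S)-5-[(triethylsilyloxy)methyl]furan-2(5H)-one | CC[Si](CC)(CC)OC[C@H]1OC(=O)C=C1 | intermediate
3 | vinylmagnesium bromide | C=C[Mg]Br | starting material
4 | iodomethane | CI | starting material
5 | bromomagnesium enolate of the C7-vinyl lactone, vinyl trans to the C6 substituent (formed in the flask) | CC[Si](CC)(CC)OC[C@H]1OC(O[Mg]Br)=C[C@@H]1C=C | intermediate
6 | (3S,4S,5S)-3-methyl-5-[(triethylsilyloxy)methyl]-4-vinyldihydrofuran-2(3H)-one (all-trans) | CC[Si](CC)(CC)OC[C@H]1OC(=O)[C@@H](C)[C@@H]1C=C | intermediate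
7 | (2S,3S,4S)-4-methyl-5-oxo-3-vinyltetrahydrofuran-2-carbaldehyde | O=C[C@H]1OC(=O)[C@@H](C)[C@@H]1C=C | intermediate
8 | ethyltriphenylphosphonium iodide | CC[P+](c1ccccc1)(c1ccccc1)c1ccccc1.[I-] | starting material
9 | ethylidenetriphenylphosphorane (formed in the flask) | CC=P(c1ccccc1)(c1ccccc1)c1ccccc1 | intermediate
10 | (1-iodoethyl)triphenylphosphonium iodide (formed in the flask) | CC(I)[P+](c1ccccc1)(c1ccccc1)c1ccccc1.[I-] | intermediate
11 | (1-iodoethylidene)triphenylphosphorane (formed in the flask) | CC(I)=P(c1ccccc1)(c1ccccc1)c1ccccc1 | intermediate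
12 | (3S,4S,5S)-5-[(Z)-2-iodoprop-1-en-1-yl]-3-methyl-4-vinyldihydrofuran-2(3H)-one | I/C(C)=C\[C@H]1OC(=O)[C@@H](C)[C@@H]1C=C | intermediate
13 | 1,2-diol from dihydroxylation of the C7 vinyl group of 12, both carbinol epimers (formed in the flask) | I/C(C)=C\[C@H]1OC(=O)[C@@H](C)[C@@H]1C(O)CO | intermediate
14 | (2S,3S,4S)-2-[(Z)-2-iodoprop-1-en-1-yl]-4-methyl-5-oxotetrahydrofuran-3-carbaldehyde | I/C(C)=C\[C@H]1OC(=O)[C@@H](C)[C@@H]1C=O | intermediate
15 | acetone | CC(C)=O | starting material
16 | all-trans lactone with (Z)-2-iodoprop-1-enyl at C6 and (R)-1-hydroxy-3-oxobutyl at C7 (8R) | I/C(C)=C\[C@H]1OC(=O)[C@@H](C)[C@@H]1[C@H](O)CC(C)=O | intermediate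
17 | C8 tert-butyldimethylsilyl ether of 16 | I/C(C)=C\[C@H]1OC(=O)[C@@H](C)[C@@H]1[C@H](O[Si](C)(C)C(C)(C)C)CC(C)=O | intermediate
18 | 3-(trimethylsilyl)propynal | C[Si](C)(C)C#CC=O | starting material
19 | coupling product: C3 carbinol (both epimers), trimethylsilyl alkyne at C1, Z C4=C5, C8 OTBS, C10 methyl ketone | C[Si](C)(C)C#CC(O)/C(C)=C\[C@H]1OC(=O)[C@@H](C)[C@@H]1[C@H](O[Si](C)(C)C(C)(C)C)CC(C)=O | intermediate
20 | terminal alkyne seco compound (C3 carbinol as both epimers) | C#CC(O)/C(C)=C\[C@H]1OC(=O)[C@@H](C)[C@@H]1[C@H](O[Si](C)(C)C(C)(C)C)CC(C)=O | intermediate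
21 | C3 alkoxide / C1 acetylide dianion of 20, drawn as the dipotassium salt (formed in the flask) | [K+].[K+].[C-]#CC([O-])/C(C)=C\[C@H]1OC(=O)[C@@H](C)[C@@H]1[C@H](O[Si](C)(C)C(C)(C)C)CC(C)=O | intermediate
22 | ten-membered enyne diol: 10R tertiary propargylic alcohol, C3 carbinol (both epimers), C8 OTBS, trans-fused lactone, Z C4=C5 | CC(C)(C)[Si](C)(C)O[C@@H]1C[C@@](C)(O)C#CC(O)/C(C)=C\[C@H]2OC(=O)[C@@H](C)[C@@H]21 | intermediate
23 | macrocyclic 4-hydroxy-2-ynone (C3 ketone) | CC(C)(C)[Si](C)(C)O[C@@H]1C[C@@](C)(O)C#CC(=O)/C(C)=C\[C@H]2OC(=O)[C@@H](C)[C@@H]21 | intermediate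
24 | macrocyclic C1,C3-diketone with free C10 hydroxyl (formed in the flask) | CC(C)(C)[Si](C)(C)O[C@@H]1C[C@@](C)(O)C(=O)CC(=O)/C(C)=C\[C@H]2OC(=O)[C@@H](C)[C@@H]21 | intermediate
25 | furanone C8 tert-butyldimethylsilyl ether (target skeleton, OTBS in place of the angelate) | CC(C)(C)[Si](C)(C)O[C@@H]1C[C@@]2(C)OC(=CC2=O)/C(C)=C\[C@H]2OC(=O)[C@@H](C)[C@@H]21 | intermediate
26 | furanone C8 alcohol | O[C@@H]1C[C@@]2(C)OC(=CC2=O)/C(C)=C\[C@H]2OC(=O)[C@@H](C)[C@@H]21 | intermediate
27 | angelic acid, (Z)-2-methylbut-2-enoic acid | C/C=C(/C)C(=O)O | starting material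
28 | angelic 2,4,6-trichlorobenzoic mixed anhydride (formed in the flask) | C/C=C(/C)C(=O)OC(=O)c1c(Cl)cc(Cl)cc1Cl | intermediate
29 | CNP0278264.1: (4Z)-furanoheliangolide 8-O-angelate, 6R,7R,8R,10R,11S in germacrane numbering | C/C=C(/C)C(=O)O[C@@H]1C[C@@]2(C)OC(=CC2=O)/C(C)=C\[C@H]2OC(=O)[C@@H](C)[C@@H]21 | target

**Step count and risks**

Total step count: 14. Longest linear sequence: 14 steps (from 1).

Steps most likely to fail:

1. Step 10 (ring closure). Possible failures are enolisation of the methyl ketone instead of addition, oligomerisation, or poor facial selectivity at C10. Fallback: the C1–C10 bond is made between two molecules and the ring is closed at C3–C4 instead. Setting out from ketone 17, the cerium acetylide of commercial 3,3-diethoxyprop-1-yne (n-BuLi, CeCl3, THF, −78 °C) is added to the C10 ketone to give the tertiary propargylic alcohol acetal F1, whose C10 epimers can be separated at this stage. Hydrolysis of the acetal (aqueous formic acid, 0 °C) gives the ynal F2. An intramolecular Nozaki–Hiyama–Kishi reaction (CrCl2, NiCl2 2 mol%, DMSO/THF, high dilution) between the C4 iodide and the C3 aldehyde then closes the ten-membered ring and comes back to the route at diol 22.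

2. Step 6 (aldol). Possible failures are poor facial selectivity if the catalyst and the C7 stereocenter are mismatched, or β-elimination that opens the lactone. Fallback: setting out from aldehyde 14, a strongly reagent-controlled methallylboration with B-methallyldiisopinocampheylborane of the (−)-α-pinene series (Et2O, −78 °C; ethanolamine work-up) should give the 8R homoallylic alcohol F3. Silylation (TBSOTf, 2,6-lutidine) gives the TBS ether F4. Cleavage of the 1,1-disubstituted olefin with OsO4/NaIO4 (selective over the iodoalkene as in step 5) comes back to the route at ketone 17.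

3. Step 12 (furanone formation). Possible failures are diversion into a Meyer–Schuster-type rearrangement of the tertiary propargylic alcohol or hydration at the wrong alkyne carbon. Fallback: setting out from ynone 23, aza-Michael addition of diethylamine at C1 (EtOH, rt) gives the enaminone F5; aqueous acetic acid/THF then effects hydrolysis and transannular cyclodehydration and comes back to the route at furanone 25.

**Further compounds**

F1 | step 10 | tertiary propargylic alcohol (10R) from 17 carrying the C1≡C2–C3H(OEt)2 chain, C4 iodide intact | I/C(C)=C\[C@H]1OC(=O)[C@@H](C)[C@@H]1[C@H](O[Si](C)(C)C(C)(C)C)C[C@@](C)(O)C#CC(OCC)OCC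
F2 | step 10 | ynal (C3 aldehyde) derived from F1 | I/C(C)=C\[C@H]1OC(=O)[C@@H](C)[C@@H]1[C@H](O[Si](C)(C)C(C)(C)C)C[C@@](C)(O)C#CC=O
F3 | step 6 | 8R homoallylic alcohol with a 2-methylallyl group at C8 | I/C(C)=C\[C@H]1OC(=O)[C@@H](C)[C@@H]1[C@H](O)CC(C)=C
F4 | step 6 | C8 tert-butyldimethylsilyl ether of F3 | I/C(C)=C\[C@H]1OC(=O)[C@@H](C)[C@@H]1[C@H](O[Si](C)(C)C(C)(C)C)CC(C)=C
F5 | step 12 | macrocyclic enaminone with a diethylamino group at C1 | CC(C)(C)[Si](C)(C)O[C@@H]1C[C@@](C)(O)C(N(CC)CC)=CC(=O)/C(C)=C\[C@H]2OC(=O)[C@@H](C)[C@@H]21
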